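**Retrosynthetic overview**
- End game: fluoride and LiOH unmask the enol, catechol and side-chain alcohol; the C3 aroyl group comes from a C3 vinyllithium and a silyl-protected 3,4-dihydroxybenzoyl chloride.
- The C5 side chain is attached by bridgehead lithiation of the bicyclic methyl enol ether and SN2 alkylation with a (2E,4S)-allylic bromide.
- Side-chain bromide: Zr-catalysed methylalumination/formaldehyde trapping of an (S)-propargylic silyl ether, whose carbinol centre comes from a ketoreductase reduction of a silyl ynone.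
- Bicyclic core: the second (diketone) ring is closed by Effenberger annulation of malonyl dichloride onto a tetrasubstituted silyl enol ether, fixing C1 and C5 relative to C7.
- The first ring (cyclohexenone) comes from a prolinol-ether-catalysed Michael addition of 5-methylhex-4-enal to methyl vinyl ketone and aldol condensation (sets C7); the arene is bought.

Assumption: 5-methylhex-4-enal and 4-methylpent-3-enoic acid are bought as such, and the enolised triketone is drawn in the tautomer of the given SMILES (the tautomers interconvert).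

Locants C1, C5, C7 refer to the bicyclo[3.3.1]nonane numbering of the target name (C1 = quaternary carbon next to CMe2, C5 = side-chain bridgehead).

**Core (steps 1–10)**

Step 1
Reactants: 1 5-methylhex-4-enal; 2 but-3-en-2-one (methyl vinyl ketone)
Product: 3 (2S)-2-(3-methylbut-2-en-1-yl)-5-oxohexanal
Conditions: (S)-2-[methoxy(diphenyl)methyl]pyrrolidine (5 mol %), ethyl 3,4-dihydroxybenzoate (20 mol %), neat, 4 °C, 36 h
Reagents that add atoms: none
Why: Enamine-catalysed asymmetric Michael addition in which the diphenyl(methoxy)methyl group shields one face of the E-enamine, so the enone adds to the other face and sets the first stereocentre (future C7) as S here; the facial sense is predicted from the steric-shielding model, and the (R)-catalyst would be used if the rotation showed the antipode.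

Step 2
Reactants: 3 (2S)-2-(3-methylbut-2-en-1-yl)-5-oxohexanal
Product: 5 (4S)-4-(3-methylbut-2-en-1-yl)cyclohex-2-en-1-one, via aldol adduct 4 (not isolated)
Conditions: LiOH·H2O (0.3 equiv), i-PrOH, rt, 24 h
Reagents that add atoms: none
Why: Intramolecular aldol condensation of the methyl ketone onto the aldehyde closes the first ring, and the gamma stereocentre is not enolised under these mild conditions.

Step 3
Reactants: 5 (4S)-4-(3-methylbut-2-en-1-yl)cyclohex-2-en-1-one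
Product: 6 trimethyl{[(3S,4S)-3-methyl-4-(3-methylbut-2-en-1-yl)cyclohex-1-en-1-yl]oxy}silane
Conditions: Me2CuLi (from MeLi and CuI, 1.3 equiv), Me3SiCl (2 equiv), THF, −78 °C; then Et3N, aq. NaHCO3 work-up
Reagents that add atoms: lithium dimethylcuprate, [Li+].C[Cu-]C; chlorotrimethylsilane, C[Si](C)(C)Cl
Why: Cuprate conjugate addition occurs anti to the C4 side chain (this methyl stereocentre is erased in step 4) and in situ silylation traps the enolate regiospecifically.

Step 4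
Reactants: 6 trimethyl{[(3S,4S)-3-methyl-4-(3-methylbut-2-en-1-yl)cyclohex-1-en-1-yl]oxy}silane
Product: 7 (4S)-3-methyl-4-(3-methylbut-2-en-1-yl)cyclohex-2-en-1-one
Conditions: Pd(OAc)2 (1.05 equiv), MeCN, rt, 12 h
Reagents that add atoms: none
Why: Saegusa–Ito oxidation, in which the palladium enolate can only eliminate a beta-hydride from C3, re-forms the enone with the methyl in place and leaves C4 untouched.

Step 5
Reactants: 7 (4S)-3-methyl-4-(3-methylbut-2-en-1-yl)cyclohex-2-en-1-one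
Product: 8 (4S)-2-iodo-3-methyl-4-(3-methylbut-2-en-1-yl)cyclohex-2-en-1-one
Conditions: I2 (2 equiv), pyridine/CH2Cl2 (1:1), 0 °C → rt
Reagents that add atoms: iodine, II
Why: Johnson alpha-iodination (pyridine conjugate addition, enolate iodination, elimination) functionalises C2 without passing through the dienolate that would racemise C4.

Step 6
Reactants: 8 (4S)-2-iodo-3-methyl-4-(3-methylbut-2-en-1-yl)cyclohex-2-en-1-one; 9 allyltributylstannane
Product: 10 (4S)-3-methyl-4-(3-methylbut-2-en-1-yl)-2-(prop-2-en-1-yl)cyclohex-2-en-1-one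
Conditions: Pd2(dba)3 (2.5 mol %), AsPh3 (10 mol %), CuI (10 mol %), NMP, 50 °C
Reagents that add atoms: none
Why: Stille cross-coupling of the alpha-iodoenone with the allylstannane installs the C2 three-carbon unit without regiochemical ambiguity.

Step 7
Reactants: 10 (4S)-3-methyl-4-(3-methylbut-2-en-1-yl)-2-(prop-2-en-1-yl)cyclohex-2-en-1-one
Product: 11 (4S)-3-methyl-2,4-bis(3-methylbut-2-en-1-yl)cyclohex-2-en-1-one
Conditions: second-generation Grubbs catalyst (5 mol %), 2-methylbut-2-ene/CH2Cl2 (1:1), 40 °C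
Reagents that add atoms: 2-methylbut-2-ene, CC=C(C)C
Why: Olefin cross-metathesis turns the terminal allyl group into prenyl, while exchange at the existing prenyl group is degenerate and the tetrasubstituted enone alkene is inert.

Step 8
Reactants: 11 (4S)-3-methyl-2,4-bis(3-methylbut-2-en-1-yl)cyclohex-2-en-1-one
Product: 12 {[(4S)-3,3-dimethyl-2,4-bis(3-methylbut-2-en-1-yl)cyclohex-1-en-1-yl]oxy}trimethylsilane
Conditions: Me2CuLi (from MeLi and CuI, 2.5 equiv), Me3SiCl (4 equiv), THF, −78 → −20 °C; then Et3N; crude product used at once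
Reagents that add atoms: lithium dimethylcuprate, [Li+].C[Cu-]C; chlorotrimethylsilane, C[Si](C)(C)Cl
Why: Silyl-chloride-accelerated cuprate conjugate addition builds the gem-dimethyl carbon and gives the tetrasubstituted silyl enol ether as a single regioisomer.

Step 9
Reactants: 12 {[(4S)-3,3-dimethyl-2,4-bis(3-methylbut-2-en-1-yl)cyclohex-1-en-1-yl]oxy}trimethylsilane; 13 malonyl dichloride
Product: 15 (1R,5S,7R)-8,8-dimethyl-1,7-bis(3-methylbut-2-en-1-yl)bicyclo[3.3.1]nonane-2,4,9-trione, via keto acid chloride 14 (not isolated)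
Conditions: Et2O, −20 °C → rt, 24 h; then aq. KOH, BnEt3NCl, rt; acidify to pH 3
Reagents that add atoms: none
Why: Effenberger-type annulation, in which the first C-acylation occurs on the enol-ether face trans to the neighbouring prenyl-bearing CH and the second, necessarily cis-diaxial C-acylation at the methylene closes the second ring, sets C1 and C5 relative to C7 with the C7 prenyl exo (equatorial).

Step 10
Reactants: 15 (1R,5S,7R)-8,8-dimethyl-1,7-bis(3-methylbut-2-en-1-yl)bicyclo[3.3.1]nonane-2,4,9-trione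
Product: 16 (1R,5S,7R)-4-methoxy-8,8-dimethyl-1,7-bis(3-methylbut-2-en-1-yl)bicyclo[3.3.1]non-3-ene-2,9-dione
Conditions: Me2SO4, K2CO3, acetone, reflux; chromatography removes the minor regioisomer (OMe next to the quaternary bridgehead)
Reagents that add atoms: dimethyl sulfate, COS(=O)(=O)OC
Why: O-Alkylation of the vinylogous acid goes mainly to the oxygen remote from the quaternary bridgehead, giving the vinylogous ester whose OMe flanks the bridgehead C–H to be lithiated.

**Side-chain bromide (steps 11–17)**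

Step 11
Reactants: 17 4-methylpent-3-enoic acid
Product: 19 N-methoxy-N,4-dimethylpent-3-enamide, via acyl imidazole 18 (not isolated)
Conditions: 1,1'-carbonyldiimidazole, CH2Cl2, 0 °C → rt; then MeNH(OMe)·HCl, rt
Reagents that add atoms: N,O-dimethylhydroxylamine hydrochloride, CNOC.Cl
Why: Weinreb amide formation through the acyl imidazole activates the acid under near-neutral conditions that do not move the beta,gamma double bond into conjugation.

Step 12
Reactants: 19 N-methoxy-N,4-dimethylpent-3-enamide; 20 ethynyltrimethylsilane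
Product: 22 6-methyl-1-(trimethylsilyl)hept-5-en-1-yn-3-one, via lithium acetylide 21 (not isolated)
Conditions: n-BuLi, THF, −78 °C; then 19, −78 → 0 °C; cold aq. NH4Cl
Reagents that add atoms: none
Why: Weinreb ketone synthesis, in which the chelated tetrahedral adduct stops at mono-addition and releases the base-sensitive skipped enynone only on mildly acidic quench.

Step 13
Reactants: 22 6-methyl-1-(trimethylsilyl)hept-5-en-1-yn-3-one
Product: 23 (3S)-6-methyl-1-(trimethylsilyl)hept-5-en-1-yn-3-ol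
Conditions: ketoreductase (NADPH-dependent alcohol dehydrogenase, S-selective variant chosen from a screening panel), NADP+ (cat.), i-PrOH (10% v/v), phosphate buffer pH 7.0, 30 °C
Reagents that add atoms: none
Why: Enzymatic asymmetric carbonyl reduction by a ketoreductase delivers hydride from NADPH to one face of the ynone in the active site, setting the side-chain carbinol as S, with i-PrOH recycling the cofactor.

Step 14
Reactants: 23 (3S)-6-methyl-1-(trimethylsilyl)hept-5-en-1-yn-3-ol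
Product: 24 tert-butyl(dimethyl){[(3S)-6-methyl-1-(trimethylsilyl)hept-5-en-1-yn-3-yl]oxy}silane
Conditions: t-BuMe2SiCl, imidazole, DMF, rt
Reagents that add atoms: tert-butyldimethylsilyl chloride, CC(C)(C)[Si](C)(C)Cl
Why: Silyl ether formation protects the carbinol for the organometallic steps without touching the stereocentre.

Step 15
Reactants: 24 tert-butyl(dimethyl){[(3S)-6-methyl-1-(trimethylsilyl)hept-5-en-1-yn-3-yl]oxy}silane
Product: 25 tert-butyl(dimethyl){[(3S)-6-methylhept-5-en-1-yn-3-yl]oxy}silane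
Conditions: K2CO3 (0.2 equiv), MeOH, rt
Reagents that add atoms: none
Why: Methanolysis cleaves the alkynyl C–Si bond selectively while the secondary alkyl silyl ether is stable to carbonate.

Step 16
Reactants: 25 tert-butyl(dimethyl){[(3S)-6-methylhept-5-en-1-yn-3-yl]oxy}silane
Product: 28 (2E,4S)-4-{[tert-butyl(dimethyl)silyl]oxy}-3,7-dimethylocta-2,6-dien-1-ol, via alkenylalane 26 (not isolated), via lithium alkenylaluminate 27 (not isolated)
Conditions: AlMe3 (3 equiv), Cp2ZrCl2 (0.25 equiv), CH2Cl2, 0 °C → rt; then n-BuLi, (CH2O)n, THF, −78 °C → rt; aq. NH4Cl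
Reagents that add atoms: trimethylaluminium, C[Al](C)C; paraformaldehyde (formaldehyde unit), C=O
Why: Negishi zirconium-catalysed carboalumination adds methyl and aluminium syn across the terminal alkyne (methyl to the internal carbon), and trapping the aluminate with formaldehyde with retention gives the E trisubstituted allylic alcohol.

Step 17
Reactants: 28 (2E,4S)-4-{[tert-butyl(dimethyl)silyl]oxy}-3,7-dimethylocta-2,6-dien-1-ol
Product: 29 {[(2E,4S)-1-bromo-3,7-dimethylocta-2,6-dien-4-yl]oxy}(tert-butyl)dimethylsilane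
Conditions: CBr4, PPh3, CH2Cl2, −20 → 0 °C; used promptly
Reagents that add atoms: tetrabromomethane, BrC(Br)(Br)Br
Why: Appel bromination converts the primary allylic alcohol by SN2 displacement without allylic transposition.

**Aroyl chloride (steps 18–19)**

Step 18
Reactants: 30 3,4-dihydroxybenzoic acid
Product: 32 3,4-bis{[tert-butyl(dimethyl)silyl]oxy}benzoic acid, via tris-silyl ester 31 (not isolated)
Conditions: t-BuMe2SiCl (3.5 equiv), imidazole, DMF, rt; then AcOH/THF/H2O (3:1:1), rt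
Reagents that add atoms: tert-butyldimethylsilyl chloride, CC(C)(C)[Si](C)(C)Cl
Why: Exhaustive silylation followed by selective hydrolysis of the labile silyl ester leaves the two aryl silyl ethers in place.

Step 19
Reactants: 32 3,4-bis{[tert-butyl(dimethyl)silyl]oxy}benzoic acid
Product: 33 3,4-bis{[tert-butyl(dimethyl)silyl]oxy}benzoyl chloride
Conditions: (COCl)2, DMF (cat.), CH2Cl2, 0 °C → rt; volatiles removed, used crude
Reagents that add atoms: oxalyl chloride, O=C(Cl)C(=O)Cl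
Why: Vilsmeier-type acid chloride formation proceeds under near-neutral conditions tolerated by aryl silyl ethers.

**Union and end game (steps 20–23)**

Step 20
Reactants: 16 (1R,5S,7R)-4-methoxy-8,8-dimethyl-1,7-bis(3-methylbut-2-en-1-yl)bicyclo[3.3.1]non-3-ene-2,9-dione; 29 {[(2E,4S)-1-bromo-3,7-dimethylocta-2,6-dien-4-yl]oxy}(tert-butyl)dimethylsilane
Product: 35 (1R,5S,7R)-5-[(2E,4S)-4-{[tert-butyl(dimethyl)silyl]oxy}-3,7-dimethylocta-2,6-dien-1-yl]-4-methoxy-8,8-dimethyl-1,7-bis(3-methylbut-2-en-1-yl)bicyclo[3.3.1]non-3-ene-2,9-dione, via bridgehead organolithium 34 (not isolated)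
Conditions: LiN(i-Pr)2 (commercial solution, 1.5 equiv), THF, −78 °C, 30 min; then 29 (1.5 equiv), −78 → 0 °C
Reagents that add atoms: none
Why: Bridgehead lithiation of the C5–H flanked by the methoxy-bearing carbon and the C9 ketone, then SN2 alkylation by the primary allylic bromide, forms the quaternary C5 with retention (a bridgehead cannot invert) and carries the side-chain stereocentre in unchanged.

Step 21
Reactants: 35 (1R,5S,7R)-5-[(2E,4S)-4-{[tert-butyl(dimethyl)silyl]oxy}-3,7-dimethylocta-2,6-dien-1-yl]-4-methoxy-8,8-dimethyl-1,7-bis(3-methylbut-2-en-1-yl)bicyclo[3.3.1]non-3-ene-2,9-dione; 33 3,4-bis{[tert-butyl(dimethyl)silyl]oxy}benzoyl chloride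
Product: 37 (1S,5S,7R)-3-(3,4-bis{[tert-butyl(dimethyl)silyl]oxy}benzoyl)-5-[(2E,4S)-4-{[tert-butyl(dimethyl)silyl]oxy}-3,7-dimethylocta-2,6-dien-1-yl]-4-methoxy-8,8-dimethyl-1,7-bis(3-methylbut-2-en-1-yl)bicyclo[3.3.1]non-3-ene-2,9-dione, via vinyllithium 36 (not isolated)
Conditions: lithium 2,2,6,6-tetramethylpiperidide (commercial solution, 2.5 equiv), THF, −78 °C; then 33 (3 equiv), −78 °C
Reagents that add atoms: none
Why: With both bridgeheads quaternary the hindered amide removes the only acidic proton (vinylic C3–H of the vinylogous ester), and the vinyllithium is C-acylated by the aroyl chloride.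

Step 22
Reactants: 37 (the C3-aroylated methyl enol ether of step 21)
Product: 38 (1S,5S,7R)-5-[(2E,4S)-4-{[tert-butyl(dimethyl)silyl]oxy}-3,7-dimethylocta-2,6-dien-1-yl]-3-(3,4-dihydroxybenzoyl)-4-hydroxy-8,8-dimethyl-1,7-bis(3-methylbut-2-en-1-yl)bicyclo[3.3.1]non-3-ene-2,9-dione
Conditions: LiOH (1 M aq., 10 equiv), 1,4-dioxane, 90 °C, argon; then 1 M HCl to pH 3 at 0 °C
Reagents that add atoms: lithium hydroxide, [Li+].[OH-]
Why: Hydroxide addition–elimination at the methoxy-bearing carbon of the acylated vinylogous ester gives the enolised triketone and also cleaves the two base-labile aryl silyl ethers, while the secondary alkyl silyl ether survives.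

Step 23
Reactants: 38 (the mono-silylated triketone of step 22)
Product: 39 (1S,5S,7R)-3-(3,4-dihydroxybenzoyl)-4-hydroxy-5-[(2E,4S)-4-hydroxy-3,7-dimethylocta-2,6-dien-1-yl]-8,8-dimethyl-1,7-bis(3-methylbut-2-en-1-yl)bicyclo[3.3.1]non-3-ene-2,9-dione (target)
Conditions: HF·pyridine, pyridine, THF, 0 °C → rt
Reagents that add atoms: none
Why: Buffered fluoride desilylation removes the last silyl ether without the acid-catalysed cyclisation of the enol onto a prenyl group.

**Compound list**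
1 | 5-methylhex-4-enal | CC(C)=CCCC=O | starting material
2 | but-3-en-2-one (methyl vinyl ketone) | CC(=O)C=C | starting material
3 | (2S)-2-(3-methylbut-2-en-1-yl)-5-oxohexanal | O=C[C@H](CC=C(C)C)CCC(C)=O | intermediate
4 | (4S)-3-hydroxy-4-(3-methylbut-2-en-1-yl)cyclohexan-1-one (aldol adduct, C3 epimers) | O=C1CC(O)[C@H](CC=C(C)C)CC1 | intermediate
5 | (4S)-4-(3-methylbut-2-en-1-yl)cyclohex-2-en-1-one | O=C1C=C[C@H](CC=C(C)C)CC1 | intermediate
6 | trimethyl{[(3S,4S)-3-methyl-4-(3-methylbut-2-en-1-yl)cyclohex-1-en-1-yl]oxy}silane (methyl trans to side chain) | C[C@@H]1C=C(O[Si](C)(C)C)CC[C@H]1CC=C(C)C | intermediate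
7 | (4S)-3-methyl-4-(3-methylbut-2-en-1-yl)cyclohex-2-en-1-one | O=C1C=C(C)[C@H](CC=C(C)C)CC1 | intermediate
8 | (4S)-2-iodo-3-methyl-4-(3-methylbut-2-en-1-yl)cyclohex-2-en-1-one | O=C1C(I)=C(C)[C@H](CC=C(C)C)CC1 | intermediate
9 | allyltributylstannane | C=CC[Sn](CCCC)(CCCC)CCCC | starting material
10 | (4S)-3-methyl-4-(3-methylbut-2-en-1-yl)-2-(prop-2-en-1-yl)cyclohex-2-en-1-one | O=C1C(CC=C)=C(C)[C@H](CC=C(C)C)CC1 | intermediate
11 | (4S)-3-methyl-2,4-bis(3-methylbut-2-en-1-yl)cyclohex-2-en-1-one | O=C1C(CC=C(C)C)=C(C)[C@H](CC=C(C)C)CC1 | intermediate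
12 | {[(4S)-3,3-dimethyl-2,4-bis(3-methylbut-2-en-1-yl)cyclohex-1-en-1-yl]oxy}trimethylsilane | C[Si](C)(C)OC1=C(CC=C(C)C)C(C)(C)[C@H](CC=C(C)C)CC1 | intermediate
13 | malonyl dichloride | O=C(Cl)CC(=O)Cl | starting material
14 | 3-[(1S,3S)-2,2-dimethyl-1,3-bis(3-methylbut-2-en-1-yl)-6-oxocyclohexyl]-3-oxopropanoyl chloride | CC(C)=CC[C@@H]1CCC(=O)[C@@](CC=C(C)C)(C(=O)CC(=O)Cl)C1(C)C | intermediate
15 | (1R,5S,7R)-8,8-dimethyl-1,7-bis(3-methylbut-2-en-1-yl)bicyclo[3.3.1]nonane-2,4,9-trione (enolised in solution) | CC(C)=CC[C@@H]1C[C@@H]2C(=O)[C@@](CC=C(C)C)(C(=O)CC2=O)C1(C)C | intermediate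
16 | (1R,5S,7R)-4-methoxy-8,8-dimethyl-1,7-bis(3-methylbut-2-en-1-yl)bicyclo[3.3.1]non-3-ene-2,9-dione | CC(C)=CC[C@@H]1C[C@@H]2C(=O)[C@@](CC=C(C)C)(C(=O)C=C2OC)C1(C)C | intermediate
17 | 4-methylpent-3-enoic acid | CC(C)=CCC(=O)O | starting material
18 | 1-(imidazol-1-yl)-4-methylpent-3-en-1-one (acyl imidazole) | CC(C)=CCC(=O)n1ccnc1 | intermediate
19 | N-methoxy-N,4-dimethylpent-3-enamide | CC(C)=CCC(=O)N(C)OC | intermediate
20 | ethynyltrimethylsilane | C#C[Si](C)(C)C | starting material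
21 | lithium (trimethylsilyl)acetylide | [Li]C#C[Si](C)(C)C | intermediate
22 | 6-methyl-1-(trimethylsilyl)hept-5-en-1-yn-3-one | CC(C)=CCC(=O)C#C[Si](C)(C)C | intermediate
23 | (3S)-6-methyl-1-(trimethylsilyl)hept-5-en-1-yn-3-ol | C[Si](C)(C)C#C[C@@H](O)CC=C(C)C | intermediate
24 | tert-butyl(dimethyl){[(3S)-6-methyl-1-(trimethylsilyl)hept-5-en-1-yn-3-yl]oxy}silane | C[Si](C)(C)C#C[C@@H](O[Si](C)(C)C(C)(C)C)CC=C(C)C | intermediate
25 | tert-butyl(dimethyl){[(3S)-6-methylhept-5-en-1-yn-3-yl]oxy}silane | C#C[C@@H](O[Si](C)(C)C(C)(C)C)CC=C(C)C | intermediate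
26 | [(1E,3S)-3-{[tert-butyl(dimethyl)silyl]oxy}-2,6-dimethylhepta-1,5-dien-1-yl]dimethylalane | C[Al](C)/C=C(\C)[C@@H](O[Si](C)(C)C(C)(C)C)CC=C(C)C | intermediate
27 | lithium butyl[(1E,3S)-3-{[tert-butyl(dimethyl)silyl]oxy}-2,6-dimethylhepta-1,5-dien-1-yl]dimethylaluminate | [Li+].CCCC[Al-](C)(C)/C=C(\C)[C@@H](O[Si](C)(C)C(C)(C)C)CC=C(C)C | intermediate
28 | (2E,4S)-4-{[tert-butyl(dimethyl)silyl]oxy}-3,7-dimethylocta-2,6-dien-1-ol | OC/C=C(\C)[C@@H](O[Si](C)(C)C(C)(C)C)CC=C(C)C | intermediate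
29 | {[(2E,4S)-1-bromo-3,7-dimethylocta-2,6-dien-4-yl]oxy}(tert-butyl)dimethylsilane | BrC/C=C(\C)[C@@H](O[Si](C)(C)C(C)(C)C)CC=C(C)C | intermediate
30 | 3,4-dihydroxybenzoic acid | OC(=O)c1ccc(O)c(O)c1 | starting material
31 | tert-butyldimethylsilyl 3,4-bis{[tert-butyl(dimethyl)silyl]oxy}benzoate | CC(C)(C)[Si](C)(C)OC(=O)c1ccc(O[Si](C)(C)C(C)(C)C)c(O[Si](C)(C)C(C)(C)C)c1 | intermediate
32 | 3,4-bis{[tert-butyl(dimethyl)silyl]oxy}benzoic acid | OC(=O)c1ccc(O[Si](C)(C)C(C)(C)C)c(O[Si](C)(C)C(C)(C)C)c1 | intermediate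
33 | 3,4-bis{[tert-butyl(dimethyl)silyl]oxy}benzoyl chloride | O=C(Cl)c1ccc(O[Si](C)(C)C(C)(C)C)c(O[Si](C)(C)C(C)(C)C)c1 | intermediate
34 | C5-lithio derivative of 16 (bridgehead organolithium) | CC(C)=CC[C@@H]1C[C@]2([Li])C(=O)[C@@](CC=C(C)C)(C(=O)C=C2OC)C1(C)C | intermediate
35 | (1R,5S,7R)-5-[(2E,4S)-4-{[tert-butyl(dimethyl)silyl]oxy}-3,7-dimethylocta-2,6-dien-1-yl]-4-methoxy-8,8-dimethyl-1,7-bis(3-methylbut-2-en-1-yl)bicyclo[3.3.1]non-3-ene-2,9-dione | CC(C)=CC[C@@H]1C[C@]2(C/C=C(\C)[C@@H](O[Si](C)(C)C(C)(C)C)CC=C(C)C)C(=O)[C@@](CC=C(C)C)(C(=O)C=C2OC)C1(C)C | intermediate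
36 | C3-lithio derivative of 35 (vinyllithium) | CC(C)=CC[C@@H]1C[C@]2(C/C=C(\C)[C@@H](O[Si](C)(C)C(C)(C)C)CC=C(C)C)C(=O)[C@@](CC=C(C)C)(C(=O)C([Li])=C2OC)C1(C)C | intermediate
37 | (1S,5S,7R)-3-(3,4-bis{[tert-butyl(dimethyl)silyl]oxy}benzoyl)-5-[(2E,4S)-4-{[tert-butyl(dimethyl)silyl]oxy}-3,7-dimethylocta-2,6-dien-1-yl]-4-methoxy-8,8-dimethyl-1,7-bis(3-methylbut-2-en-1-yl)bicyclo[3.3.1]non-3-ene-2,9-dione | CC(C)=CC[C@@H]1C[C@]2(C/C=C(\C)[C@@H](O[Si](C)(C)C(C)(C)C)CC=C(C)C)C(=O)[C@@](CC=C(C)C)(C(=O)C(C(=O)c3ccc(O[Si](C)(C)C(C)(C)C)c(O[Si](C)(C)C(C)(C)C)c3)=C2OC)C1(C)C | intermediate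
38 | (1S,5S,7R)-5-[(2E,4S)-4-{[tert-butyl(dimethyl)silyl]oxy}-3,7-dimethylocta-2,6-dien-1-yl]-3-(3,4-dihydroxybenzoyl)-4-hydroxy-8,8-dimethyl-1,7-bis(3-methylbut-2-en-1-yl)bicyclo[3.3.1]non-3-ene-2,9-dione | CC(C)=CC[C@@H]1C[C@]2(C/C=C(\C)[C@@H](O[Si](C)(C)C(C)(C)C)CC=C(C)C)C(=O)[C@@](CC=C(C)C)(C(=O)C(C(=O)c3ccc(O)c(O)c3)=C2O)C1(C)C | intermediate
39 | (1S,5S,7R)-3-(3,4-dihydroxybenzoyl)-4-hydroxy-5-[(2E,4S)-4-hydroxy-3,7-dimethylocta-2,6-dien-1-yl]-8,8-dimethyl-1,7-bis(3-methylbut-2-en-1-yl)bicyclo[3.3.1]non-3-ene-2,9-dione | CC(C)=CC[C@@H]1C[C@]2(C/C=C(\C)[C@@H](O)CC=C(C)C)C(=O)[C@@](CC=C(C)C)(C(=O)C(C(=O)c3ccc(O)c(O)c3)=C2O)C1(C)C | target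

**Totals**
Total step count: 23. Longest linear sequence: 14 steps (steps 1–10, then 20–23).

**Three steps most likely to fail, with fallbacks**

Step 9 (Effenberger annulation). This step is typically low-yielding, and HCl is generated in the presence of two prenyl groups. The fallback sets out from 12 and comes back at 16, bypassing 15 and step 10. MeLi (THF, 0 °C) cleaves 12 to lithium (4S)-3,3-dimethyl-2,4-bis(3-methylbut-2-en-1-yl)cyclohex-1-en-1-olate F1. Addition of F1 to bought 3-(trimethylsilyl)prop-2-ynal at −78 °C gives the aldol adduct (2R,4S)-2-[1-hydroxy-3-(trimethylsilyl)prop-2-yn-1-yl]-3,3-dimethyl-2,4-bis(3-methylbut-2-en-1-yl)cyclohexan-1-one F2, with the same facial preference as the acylation. Dess–Martin periodinane gives the ynone (2S,4S)-3,3-dimethyl-2,4-bis(3-methylbut-2-en-1-yl)-2-[3-(trimethylsilyl)prop-2-ynoyl]cyclohexan-1-one F3. N-Bromosuccinimide with AgNO3 (cat.) in acetone exchanges silicon for bromine to give (2S,4S)-2-(3-bromoprop-2-ynoyl)-3,3-dimethyl-2,4-bis(3-methylbut-2-en-1-yl)cyclohexan-1-one F4. t-BuMe2SiOTf/Et3N gives the silyl enol ether 3-bromo-1-[(1S,3R)-6-{[tert-butyl(dimethyl)silyl]oxy}-2,2-dimethyl-1,3-bis(3-methylbut-2-en-1-yl)cyclohex-5-en-1-yl]prop-2-yn-1-one F5. The cationic gold complex [(2-biphenylyl)(t-Bu)2P]Au(NCMe)SbF6 (5 mol %, wet acetone) then effects 6-endo-dig carbocyclisation to (1R,5R,7R)-4-bromo-8,8-dimethyl-1,7-bis(3-methylbut-2-en-1-yl)bicyclo[3.3.1]non-3-ene-2,9-dione F6. NaOMe in MeOH (addition–elimination) converts F6 into 16 as a single regioisomer.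

Step 16 (carboalumination next to a bulky silyloxy group). It can be sluggish or poorly regioselective. The fallback sets out from 25 and comes back at 28. n-BuLi (THF, −78 °C) gives the lithium acetylide lithium (3S)-3-{[tert-butyl(dimethyl)silyl]oxy}-6-methylhept-5-en-1-yn-1-ide F7, which is trapped with paraformaldehyde to give (4S)-4-{[tert-butyl(dimethyl)silyl]oxy}-7-methyloct-6-en-2-yn-1-ol F8. NaAlH2(OCH2CH2OCH3)2 in THF at 0 °C effects hydroxyl-directed trans-hydroalumination to the sodium cyclic alkenylaluminate F9. Iodination (I2, −78 °C) gives (2Z,4S)-4-{[tert-butyl(dimethyl)silyl]oxy}-3-iodo-7-methylocta-2,6-dien-1-ol F10. Negishi coupling with MeZnCl and Pd(PPh3)4 replaces iodine by methyl with retention of alkene geometry and gives 28.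

Step 21 (late-stage C-acylation of a hindered vinyllithium with a bulky, electron-rich aroyl chloride). The fallback sets out from 35 and comes back at 37. Bought 3,4-dihydroxybenzaldehyde is silylated (t-BuMe2SiCl, imidazole, DMF) to 3,4-bis{[tert-butyl(dimethyl)silyl]oxy}benzaldehyde F11. Vinyllithium 36, generated from 35 as in step 21, is added to F11 at −78 °C to give the carbinol (1S,5S,7R)-3-[(3,4-bis{[tert-butyl(dimethyl)silyl]oxy}phenyl)(hydroxy)methyl]-5-[(2E,4S)-4-{[tert-butyl(dimethyl)silyl]oxy}-3,7-dimethylocta-2,6-dien-1-yl]-4-methoxy-8,8-dimethyl-1,7-bis(3-methylbut-2-en-1-yl)bicyclo[3.3.1]non-3-ene-2,9-dione F12 (carbinol epimers). Dess–Martin periodinane (NaHCO3-buffered) oxidises F12 to 37.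

The bridgehead alkylation (step 20) is judged less risky because the electrophile is a geranyl-type primary allylic bromide, close to the prenyl bromide for which this lithiation–alkylation is established.

**Further compounds**
F1 | step 9 | lithium (4S)-3,3-dimethyl-2,4-bis(3-methylbut-2-en-1-yl)cyclohex-1-en-1-olate | [Li]OC1=C(CC=C(C)C)C(C)(C)[C@H](CC=C(C)C)CC1
F2 | step 9 | (2R,4S)-2-[1-hydroxy-3-(trimethylsilyl)prop-2-yn-1-yl]-3,3-dimethyl-2,4-bis(3-methylbut-2-en-1-yl)cyclohexan-1-one (carbinol epimers) | CC(C)=CC[C@@H]1CCC(=O)[C@@](CC=C(C)C)(C(O)C#C[Si](C)(C)C)C1(C)C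
F3 | step 9 | (2S,4S)-3,3-dimethyl-2,4-bis(3-methylbut-2-en-1-yl)-2-[3-(trimethylsilyl)prop-2-ynoyl]cyclohexan-1-one | CC(C)=CC[C@@H]1CCC(=O)[C@@](CC=C(C)C)(C(=O)C#C[Si](C)(C)C)C1(C)C
F4 | step 9 | (2S,4S)-2-(3-bromoprop-2-ynoyl)-3,3-dimethyl-2,4-bis(3-methylbut-2-en-1-yl)cyclohexan-1-one | CC(C)=CC[C@@H]1CCC(=O)[C@@](CC=C(C)C)(C(=O)C#CBr)C1(C)C
F5 | step 9 | 3-bromo-1-[(1S,3R)-6-{[tert-butyl(dimethyl)silyl]oxy}-2,2-dimethyl-1,3-bis(3-methylbut-2-en-1-yl)cyclohex-5-en-1-yl]prop-2-yn-1-one | CC(C)=CC[C@@H]1CC=C(O[Si](C)(C)C(C)(C)C)[C@@](CC=C(C)C)(C(=O)C#CBr)C1(C)C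
F6 | step 9 | (1R,5R,7R)-4-bromo-8,8-dimethyl-1,7-bis(3-methylbut-2-en-1-yl)bicyclo[3.3.1]non-3-ene-2,9-dione | CC(C)=CC[C@@H]1C[C@@H]2C(=O)[C@@](CC=C(C)C)(C(=O)C=C2Br)C1(C)C
F7 | step 16 | lithium (3S)-3-{[tert-butyl(dimethyl)silyl]oxy}-6-methylhept-5-en-1-yn-1-ide | [Li]C#C[C@@H](O[Si](C)(C)C(C)(C)C)CC=C(C)C
F8 | step 16 | (4S)-4-{[tert-butyl(dimethyl)silyl]oxy}-7-methyloct-6-en-2-yn-1-ol | OCC#C[C@@H](O[Si](C)(C)C(C)(C)C)CC=C(C)C
F9 | step 16 | sodium cyclic alkenylaluminate (2,2-bis(2-methoxyethoxy)-1,2-oxaluminol-3-ene carrying the (1S)-1-{[tert-butyl(dimethyl)silyl]oxy}-4-methylpent-3-en-1-yl group on the aluminium-bound alkene carbon) | [Na+].COCCO[Al-]1(OCCOC)OCC=C1[C@@H](O[Si](C)(C)C(C)(C)C)CC=C(C)C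
F10 | step 16 | (2Z,4S)-4-{[tert-butyl(dimethyl)silyl]oxy}-3-iodo-7-methylocta-2,6-dien-1-ol | OC/C=C(\I)[C@@H](O[Si](C)(C)C(C)(C)C)CC=C(C)C
F11 | step 21 | 3,4-bis{[tert-butyl(dimethyl)silyl]oxy}benzaldehyde | O=Cc1ccc(O[Si](C)(C)C(C)(C)C)c(O[Si](C)(C)C(C)(C)C)c1
F12 | step 21 | (1S,5S,7R)-3-[(3,4-bis{[tert-butyl(dimethyl)silyl]oxy}phenyl)(hydroxy)methyl]-5-[(2E,4S)-4-{[tert-butyl(dimethyl)silyl]oxy}-3,7-dimethylocta-2,6-dien-1-yl]-4-methoxy-8,8-dimethyl-1,7-bis(3-methylbut-2-en-1-yl)bicyclo[3.3.1]non-3-ene-2,9-dione (carbinol epimers) | CC(C)=CC[C@@H]1C[C@]2(C/C=C(\C)[C@@H](O[Si](C)(C)C(C)(C)C)CC=C(C)C)C(=O)[C@@](CC=C(C)C)(C(=O)C(C(O)c3ccc(O[Si](C)(C)C(C)(C)C)c(O[Si](C)(C)C(C)(C)C)c3)=C2OC)C1(C)C
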